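Readings and results are calculated from invented constants; scatter was added.

The ratio to watch in the amber flask stands at 0.396: target over whatever has left the starting material without showing as target, the split, here taken from its last two readings.

the same everywhere: starting material 20 mM; catalyst 0.50 mM
- amber: temperature 40 °C; the very flask that is asked about, followed so far
- violet: temperature 25 °C; run made earlier
- flask: temperature 40 °C; time 25 h

| run | time / h | target / % | starting material / % |
|---|---|---|---|
| amber | 1.33 | 8 | 54 |
| amber | 4.00 | 15 | 34 |
| amber | 8.00 | 23 | 21 |
| amber | 10.0 | 24 | 13 |
| amber | 15.0 | 29 | 5 |
| amber | 20.0 | 28 | 5 |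
| amber | 25.0 | 27 | 1 |
| violet | 3.00 | 7 | 62 |
| violet | 8.00 | 10 | 35 |
| violet | 15.0 | 7 | 22 |
| violet | 20.0 | 6 | 17 |
| violet | 30.0 | 5 | 13 |
| violet | 40.0 | 6 | 3 |
| violet | 48.0 | 8 | 3 |

(readings scatter by 1.5 percentage points)

- maple: at 25 h take out 90% of the target then present, then wait 25 h
- alder: change nothing and wait 25 h more
- larch: at 25 h add catalyst, 100% of the amount charged, then wait 25 h
- birch: at 25 h raise the temperature by 15 K, then wait 25 h

- removed target is counted in
- additions bring no volume worth counting

* target, in percent of the starting material first charged, at 25 h
* which option adds most target ("none" when 2 percentage points or less is all one gets) (maple / alder / larch / birch / none)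
* target present, with what was taken out counted in, in percent of the starting material first charged, after alder
* target present, with what was taken out counted in, in percent of the starting material first charged, after larch

Test the split first. In the amber run it reads 0.411 at 8.00 h, and it stays near that while starting material falls from 21% to 1%. In the violet run target reads 10% at 8.00 h, then 5% to 8% over the later readings, so its loss stops short of zero. Read this as a balance between target and a hidden form, that is, thermodynamic control.

The violet split, read from that run's last two readings and so carrying their scatter, is 0.0778, so the step between the runs multiplies the read split by about 5.09. Birch repeats that step of 15 K, so I reckon a split of 2.01.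

Now turn splits into shares of target, 0.284 and 0.668. My reckoning starts near 27.5%. I reckon alder and larch each at a gain of 0.28 percentage points, the share of target on the starting material last read. I reckon birch at a gain of 38 points and maple at 18 points. Both figures assume the hidden material returns entire, and the split cannot show that, so one number is not enough for the sizes. I choose birch.

The forecast gives 28% now, 27.5% after alder, 27.5% after larch, and best none: “Heating has no feedstock either”.

The flask gives 27.3%, 27.8% after alder, 27.8% after larch, and best birch.

    starting material ⇌ other conformer (K = 0.531, k = 2.05 × 10⁻⁴ /s, Ea = 91.0 kJ/mol, ΔH = −33.0 kJ/mol)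
    starting material + catalyst → catalyst + target (k = 0.0852 /M/s, Ea = 46.0 kJ/mol)
    target + catalyst ⇌ isomer of the product B + catalyst, rate k3*[catalyst]*[target] forward; the back reaction follows from the equilibrium constant (K = 1.41, k = 0.500 /M/s, Ea = 44.0 kJ/mol, ΔH = −89.0 kJ/mol)
    catalyst + other conformer → catalyst + isomer of the product A (k = 0.0880 /M/s, Ea = 67.0 kJ/mol)
    (constants at 40 °C)

Forecast and flask part on best: birch adds 24 points, less than I reckoned, maple 15 points, alder 0.46 points, larch 0.47 points. Now ask whether the amber flask has come to rest. Left ten times as long, its target goes from 27.3% to 27.8%, and its split from 0.383 to 0.385. The same flask run at 65 °C throughout stands at a higher split, 1.86, after 25.0 h.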